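**Plan**

- **Cuts (labdane numbering):** C12–C13 (butenolide joined by B-alkyl Suzuki coupling); both C4–CH2OH bonds (back to a C4 ketone); C9–C10; then C4 is re-bonded to C10, which contracts ring A to the cyclopentane of a 1-hydroxy-5-methylbicyclo[3.1.0]hexane whose cyclopropane CH (C5) carries the C6–C9 enoate chain; finally C8=C9 (olefination) and the C4–C5/C4–C10 pair (carbene addition to an alkene).
- **Enabling feature:** in ring A (C1–C2–C3–C4–C5–C10) the carbon that ends as C(CH2OH)2 (C4) and the methyl-bearing quaternary carbon (C10) are 1,3-related through C5. With C4 as a carbinol carbon they are the two bridgeheads of a cyclopropanol. One-electron oxidation breaks the strained C4–C10 bond, which gives the ring A ketone and a tertiary C10 radical that closes ring B on C9 of an alkene activated by the C17 ester on C8.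
- **Forward order:** acyclic E-alkene diazo ketone; cyclopentane and cyclopropane in one step (step 7); Baeyer–Villiger to the cyclopropanol; rings A and B in one operation (step 9); C4 ketone to C(CH2OH)2, ester to aldehyde; the preformed butenolide ring is joined last.
- **Stereochemistry:** the E alkene and the chiral dirhodium catalyst fix the cyclopropane; only C5 survives ring opening and directs the chair-like closure (trans fusion, C10); the Z enoate sets C9; C8 is set by equilibration to the equatorial ester (later aldehyde).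

Key step: step 9

Remark: labdane numbering (C1–C20) is used in the text, and the SMILES strings define all configurations.
Remark: the Rh2(PTTL)4 antipode that gives the cyclopropane enantiomer drawn for 14 is the one used.

**Route**

Step 1
Reactants: 1 5-chloropent-1-yne; 2 oxirane
Product: 5 (3E)-7-chloro-4-methylhept-3-en-1-ol, via alkenylalane 3 (not isolated), via lithium aluminate 4 (not isolated)
Conditions: Me3Al, Cp2ZrCl2 (cat.), CH2Cl2, 0 °C to rt; then n-BuLi, hexane/THF, −30 °C; oxirane, −30 to 0 °C; aqueous work-up
Reagents that add atoms: trimethylaluminium, C[Al](C)C; n-butyllithium, [Li]CCCC (butyl and lithium stay only in 4)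
Why: Zirconium-catalysed Negishi carboalumination adds CH3 and Al syn across the terminal alkyne, and the derived aluminate opens oxirane with retention at the alkenyl carbon, which fixes the E trisubstituted alkene (future C5=C10).

Step 2
Reactants: 5 (3E)-7-chloro-4-methylhept-3-en-1-ol
Product: 6 (3E)-7-chloro-1-iodo-4-methylhept-3-ene
Conditions: I2, PPh3, imidazole, CH2Cl2, 0 °C to rt
Reagents that add atoms: iodine, II
Why: Appel iodination converts the primary alcohol into the iodide and leaves the primary chloride untouched, so the two chain ends differ in reactivity.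

Step 3
Reactants: 6 (3E)-7-chloro-1-iodo-4-methylhept-3-ene; 7 methyl 2-[bis(2,2,2-trifluoroethoxy)phosphoryl]acetate
Product: 8 methyl (5E)-2-[bis(2,2,2-trifluoroethoxy)phosphoryl]-9-chloro-6-methylnon-5-enoate (racemic)
Conditions: NaH, DMSO, rt
Reagents that add atoms: none
Why: C-alkylation of the stabilised phosphonoacetate anion by the primary iodide (chemoselective over the chloride) should give the α-substituted Still–Gennari reagent; its new centre is racemic and disappears in step 4.

Step 4
Reactants: 8 methyl (5E)-2-[bis(2,2,2-trifluoroethoxy)phosphoryl]-9-chloro-6-methylnon-5-enoate; 9 3-(trimethylsilyl)prop-2-ynal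
Product: 10 methyl (2Z)-2-[(3E)-7-chloro-4-methylhept-3-en-1-yl]-5-(trimethylsilyl)pent-2-en-4-ynoate
Conditions: KN(SiMe3)2, 18-crown-6, THF, −78 °C
Reagents that add atoms: none
Why: Still–Gennari olefination with the bis(trifluoroethyl) phosphonate under dissociating conditions should give the trisubstituted enoate with ester and alkynyl group cis (2Z), the geometry that later places the C9 substituent equatorial.

Step 5
Reactants: 10 methyl (2Z)-2-[(3E)-7-chloro-4-methylhept-3-en-1-yl]-5-(trimethylsilyl)pent-2-en-4-ynoate; 11 pentane-2,4-dione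
Product: 12 methyl (2Z)-2-[(3E)-8-acetyl-4-methyl-9-oxodec-3-en-1-yl]-5-(trimethylsilyl)pent-2-en-4-ynoate
Conditions: K2CO3, NaI (cat.), DMF, 60 °C
Reagents that add atoms: none
Why: C-alkylation of the acetylacetone anion by the primary chloride with in situ Finkelstein activation installs the future C4 together with its acetyl handle.

Step 6
Reactants: 12 methyl (2Z)-2-[(3E)-8-acetyl-4-methyl-9-oxodec-3-en-1-yl]-5-(trimethylsilyl)pent-2-en-4-ynoate
Product: 13 methyl (2Z)-2-[(3E)-8-diazo-4-methyl-9-oxodec-3-en-1-yl]-5-(trimethylsilyl)pent-2-en-4-ynoate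
Conditions: 4-acetamidobenzenesulfonyl azide, DBU, MeCN, 0 °C to rt
Reagents that add atoms: 4-acetamidobenzenesulfonyl azide, CC(=O)Nc1ccc(cc1)S(=O)(=O)N=[N+]=[N-]
Why: Regitz deacylative diazo transfer puts N2 on the tertiary carbon of the 1,3-diketone and removes one acetyl group as the N-acetylsulfonamide, which gives the α-alkyl α-diazo ketone.

Step 7
Reactants: 13 methyl (2Z)-2-[(3E)-8-diazo-4-methyl-9-oxodec-3-en-1-yl]-5-(trimethylsilyl)pent-2-en-4-ynoate
Product: 14 methyl (2Z)-2-{2-[(1S,5S,6S)-1-acetyl-5-methylbicyclo[3.1.0]hexan-6-yl]ethyl}-5-(trimethylsilyl)pent-2-en-4-ynoate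
Conditions: Rh2(PTTL)4 (dirhodium tetrakis[N-phthaloyl-tert-leucinate], 0.5 mol %; enantiomer chosen for the configuration of 14), CH2Cl2, −78 to −40 °C, slow addition of 13
Reagents that add atoms: none
Why: Intramolecular cyclopropanation by the dirhodium carbene closes cyclopentane and cyclopropane together; the addition is stereospecific (the E alkene puts the side chain on C6 cis to the bridgehead methyl), the chiral carboxylate ligands choose the alkene face, and the bulky ligand at low temperature should hold back the 1,2-hydride shift to the enone.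

Step 8
Reactants: 14 methyl (2Z)-2-{2-[(1S,5S,6S)-1-acetyl-5-methylbicyclo[3.1.0]hexan-6-yl]ethyl}-5-(trimethylsilyl)pent-2-en-4-ynoate
Product: 16 methyl (2Z)-2-{2-[(1S,5S,6S)-1-hydroxy-5-methylbicyclo[3.1.0]hexan-6-yl]ethyl}pent-2-en-4-ynoate, via acetate 15 (not isolated)
Conditions: (CF3CO)2O, urea·H2O2, Na2HPO4, CH2Cl2, 0 °C; then K2CO3 (cat.), MeOH, 0 °C
Reagents that add atoms: trifluoroperacetic acid (made in the flask), OOC(=O)C(F)(F)F
Why: Baeyer–Villiger oxidation with migration of the tertiary cyclopropyl group (retention of configuration) in preference to methyl gives the cyclopropyl acetate, and mild methanolysis then frees the cyclopropanol and also removes the alkynyl silyl group.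

Step 9
Reactants: 16 methyl (2Z)-2-{2-[(1S,5S,6S)-1-hydroxy-5-methylbicyclo[3.1.0]hexan-6-yl]ethyl}pent-2-en-4-ynoate
Product: 17 methyl 1-ethynyl-8a-methyl-5-oxodecahydronaphthalene-2-carboxylate (trans-fused; ethynyl cis to the 8a-methyl; both C2 epimers)
Conditions: Mn(pic)3 (manganese tris(pyridine-2-carboxylate), 2.2 equiv), Bu3SnH (slow addition), DMF, 0 °C, high dilution; chromatography
Reagents that add atoms: none
Why: Trivalent manganese oxidises the tertiary cyclopropanol O–H to an alkoxy radical, whose strain-driven β-scission breaks the internal C4–C10 bond (tertiary radical, favoured over the secondary radical from external C4–C5 cleavage) and so enlarges the cyclopentane to the cyclohexanone ring A with the radical at C10. This β-keto radical adds to C9 of the Z enoate in a 6-endo-trig Giese closure of ring B, and the α-ester radical at C8 takes hydrogen from Bu3SnH while the stannyl radical is oxidised by a second Mn(pic)3. The closest known reaction type is the Mn(pic)3-mediated ring expansion of bicyclic cyclopropanols to cyclic β-keto radicals with intramolecular radical cyclisation, together with the 6-endo closures of tertiary cyclohexyl radicals in oxidative polyene radical cyclisations. Ring A arises by one-carbon ring expansion (bicyclo[3.1.0]hexane to cyclohexanone) and ring B by 6-endo-trig radical cyclisation. C5, the only stereocentre of 16 that survives, holds its chain equatorial in a chair-like transition state, so that C9 bonds to the C10 face syn to H-5 (trans fusion, quaternary C10) and the Z enoate geometry (C7 trans to ethynyl) places the C9 substituent equatorial; C8 forms unselectively and is corrected in step 10. The step needs internal over external cyclopropane cleavage, 6-endo over 5-exo closure (attack at the fully substituted, polarity-mismatched C8 is disfavoured) and cyclisation faster than tin hydride reduction or re-closure onto the carbonyl; radical stability, enoate polarity and slow hydride addition at high dilution should secure these, and any cis-fused isomer is removed by chromatography before base is applied.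

Step 10
Reactants: 17 methyl 1-ethynyl-8a-methyl-5-oxodecahydronaphthalene-2-carboxylate (both C2 epimers)
Product: 18 methyl (1S,2S,4aS,8aS)-1-ethynyl-8a-methyl-5-oxodecahydronaphthalene-2-carboxylate
Conditions: NaOMe (cat.), MeOH, rt
Reagents that add atoms: none
Why: Base equilibration through the ester enolate should move C8 to the equatorial epimer trans to the C9 ethynyl group; C5 is expected to stay in the more stable trans-fused arrangement, and C9 and C10 cannot enolise.

Step 11
Reactants: 18 methyl (1S,2S,4aS,8aS)-1-ethynyl-8a-methyl-5-oxodecahydronaphthalene-2-carboxylate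
Product: 20 methyl 1-ethynyl-5-formyl-8a-methyldecahydronaphthalene-2-carboxylate (ring stereocentres as in 18; both epimers at the formyl-bearing carbon), via enol ether 19 (not isolated)
Conditions: Ph3P(CH2OMe)Cl, KN(SiMe3)2 (excess ylide), THF, 0 °C to rt; then 2 M HCl, THF, rt
Reagents that add atoms: (methoxymethyl)triphenylphosphonium chloride, [Cl-].COC[P+](c1ccccc1)(c1ccccc1)c1ccccc1; water, O
Why: Wittig methoxymethylenation of the C4 ketone and acid hydrolysis of the enol ether give the one-carbon homologated aldehyde; the new C4 centre needs no control because it stops being a stereocentre in step 12.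

Step 12
Reactants: 20 methyl 1-ethynyl-5-formyl-8a-methyldecahydronaphthalene-2-carboxylate
Product: 22 methyl 1-ethynyl-5,5-bis(hydroxymethyl)-8a-methyldecahydronaphthalene-2-carboxylate (ring stereocentres as in 18), via hydroxy aldehyde 21 (not isolated)
Conditions: 37% aq. HCHO, K2CO3, MeOH, 50 °C; then NaBH4, 0 °C
Reagents that add atoms: formaldehyde, C=O
Why: Crossed aldol reaction of the α-branched aldehyde with formaldehyde (Tollens-type hydroxymethylation, which leaves no α-hydrogen) followed by borohydride reduction in the same pot should give the geminal bis(hydroxymethyl) group without touching the ester.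

Step 13
Reactants: 22 methyl 1-ethynyl-5,5-bis(hydroxymethyl)-8a-methyldecahydronaphthalene-2-carboxylate
Product: 23 acetonide of 22 (2,2-dimethyl-1,3-dioxane spiro-fused at C4; methyl ester and ethynyl retained)
Conditions: Me2C(OMe)2, pyridinium p-toluenesulfonate (cat.), CH2Cl2, rt
Reagents that add atoms: 2,2-dimethoxypropane, COC(C)(C)OC
Why: Acid-catalysed transacetalisation closes the six-membered isopropylidene acetal of the 1,3-diol and so separates these two hydroxyls from the C17 oxygen that comes next.

Step 14
Reactants: 23 acetonide of 22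
Product: 24 C17 primary alcohol (hydroxymethyl in place of the methyl ester of 23; acetonide and ethynyl retained)
Conditions: LiAlH4, THF, 0 °C
Reagents that add atoms: none
Why: Hydride reduction of the methyl ester gives the primary alcohol without change at C8.

Step 15
Reactants: 24 C17 primary alcohol
Product: 25 C9-vinyl alcohol (vinyl in place of the ethynyl group of 24)
Conditions: H2 (1 atm), Pd/CaCO3 poisoned with Pb(OAc)2, quinoline, EtOAc, rt
Reagents that add atoms: none
Why: Lindlar semihydrogenation of the terminal alkyne should stop at the vinyl group needed for hydroboration.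

Step 16
Reactants: 25 C9-vinyl alcohol; 26 3-bromofuran-2(5H)-one
Product: 28 butenolide alcohol (3-substituted furan-2(5H)-one joined through C11–C12 to C9; C17 hydroxymethyl; acetonide), via alkylborane 27 (not isolated)
Conditions: 9-BBN (2.5 equiv), THF, rt; then 26, Pd(dppf)Cl2 (5 mol %), AsPh3, Cs2CO3, DMF/H2O, rt
Reagents that add atoms: 9-borabicyclo[3.3.1]nonane, B1C2CCCC1CCC2 (its boron groups stay only in 27)
Why: Anti-Markovnikov hydroboration of the vinyl group and B-alkyl Suzuki–Miyaura coupling with the α-bromobutenolide form the C12–C13 bond and bring in the butenolide intact.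

Step 17
Reactants: 28 butenolide alcohol
Product: 29 butenolide aldehyde acetonide (C17 formyl in place of the hydroxymethyl of 28)
Conditions: Dess–Martin periodinane, NaHCO3, CH2Cl2, 0 °C to rt
Reagents that add atoms: none
Why: Dess–Martin oxidation of the only free alcohol gives the equatorial C8 aldehyde under buffered conditions that should not epimerise it.

Step 18
Reactants: 29 butenolide aldehyde acetonide
Product: 30 (1R,2S,4aS,8aS)-5,5-bis(hydroxymethyl)-8a-methyl-1-[2-(2-oxo-2,5-dihydrofuran-3-yl)ethyl]decahydronaphthalene-2-carbaldehyde (target)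
Conditions: AcOH/THF/H2O, 40 °C
Reagents that add atoms: none
Why: Mild aqueous acid hydrolyses the acetonide; the equatorial aldehyde (the thermodynamic C8 epimer) and the butenolide should survive.

**Compound list**

1 | 5-chloropent-1-yne | C#CCCCCl | starting material
2 | oxirane | C1CO1 | starting material
3 | [(1E)-5-chloro-2-methylpent-1-en-1-yl]dimethylalumane | C[Al](C)/C=C(\C)CCCCl | intermediate
4 | lithium butyl[(1E)-5-chloro-2-methylpent-1-en-1-yl]dimethylaluminate | [Li+].CCCC[Al-](C)(C)/C=C(\C)CCCCl | intermediate
5 | (3E)-7-chloro-4-methylhept-3-en-1-ol | OCC/C=C(\C)CCCCl | intermediate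
6 | (3E)-7-chloro-1-iodo-4-methylhept-3-ene | ICC/C=C(\C)CCCCl | intermediate
7 | methyl 2-[bis(2,2,2-trifluoroethoxy)phosphoryl]acetate | COC(=O)CP(=O)(OCC(F)(F)F)OCC(F)(F)F | starting material
8 | methyl (5E)-2-[bis(2,2,2-trifluoroethoxy)phosphoryl]-9-chloro-6-methylnon-5-enoate (racemic) | COC(=O)C(CC/C=C(\C)CCCCl)P(=O)(OCC(F)(F)F)OCC(F)(F)F | intermediate
9 | 3-(trimethylsilyl)prop-2-ynal | C[Si](C)(C)C#CC=O | starting material
10 | methyl (2Z)-2-[(3E)-7-chloro-4-methylhept-3-en-1-yl]-5-(trimethylsilyl)pent-2-en-4-ynoate | ClCCC/C(C)=C/CC/C(C(=O)OC)=C/C#C[Si](C)(C)C | intermediate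
11 | pentane-2,4-dione | CC(=O)CC(C)=O | starting material
12 | methyl (2Z)-2-[(3E)-8-acetyl-4-methyl-9-oxodec-3-en-1-yl]-5-(trimethylsilyl)pent-2-en-4-ynoate | CC(=O)C(C(C)=O)CCC/C(C)=C/CC/C(C(=O)OC)=C/C#C[Si](C)(C)C | intermediate
13 | methyl (2Z)-2-[(3E)-8-diazo-4-methyl-9-oxodec-3-en-1-yl]-5-(trimethylsilyl)pent-2-en-4-ynoate | CC(=O)C(=[N+]=[N-])CCC/C(C)=C/CC/C(C(=O)OC)=C/C#C[Si](C)(C)C | intermediate
14 | methyl (2Z)-2-{2-[(1S,5S,6S)-1-acetyl-5-methylbicyclo[3.1.0]hexan-6-yl]ethyl}-5-(trimethylsilyl)pent-2-en-4-ynoate (side chain on C6 cis to the 5-methyl) | CC(=O)[C@]12CCC[C@@]1(C)[C@@H]2CC/C(C(=O)OC)=C/C#C[Si](C)(C)C | intermediate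
15 | methyl (2Z)-2-{2-[(1S,5S,6S)-1-(acetyloxy)-5-methylbicyclo[3.1.0]hexan-6-yl]ethyl}-5-(trimethylsilyl)pent-2-en-4-ynoate | CC(=O)O[C@]12CCC[C@@]1(C)[C@@H]2CC/C(C(=O)OC)=C/C#C[Si](C)(C)C | intermediate
16 | methyl (2Z)-2-{2-[(1S,5S,6S)-1-hydroxy-5-methylbicyclo[3.1.0]hexan-6-yl]ethyl}pent-2-en-4-ynoate | O[C@]12CCC[C@@]1(C)[C@@H]2CC/C(C(=O)OC)=C/C#C | intermediate
17 | methyl 1-ethynyl-8a-methyl-5-oxodecahydronaphthalene-2-carboxylate (trans-fused; ethynyl cis to the 8a-methyl; both C2 epimers) | C[C@@]12CCCC(=O)[C@H]1CCC(C(=O)OC)[C@H]2C#C | intermediate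
18 | methyl (1S,2S,4aS,8aS)-1-ethynyl-8a-methyl-5-oxodecahydronaphthalene-2-carboxylate (trans-fused; ester and ethynyl equatorial) | C[C@@]12CCCC(=O)[C@H]1CC[C@H](C(=O)OC)[C@H]2C#C | intermediate
19 | methyl 1-ethynyl-5-(methoxymethylidene)-8a-methyldecahydronaphthalene-2-carboxylate (ring stereocentres as in 18; E/Z mixture) | C[C@@]12CCCC(=COC)[C@H]1CC[C@H](C(=O)OC)[C@H]2C#C | intermediate
20 | methyl 1-ethynyl-5-formyl-8a-methyldecahydronaphthalene-2-carboxylate (ring stereocentres as in 18; both epimers at the formyl-bearing carbon) | C[C@@]12CCCC(C=O)[C@H]1CC[C@H](C(=O)OC)[C@H]2C#C | intermediate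
21 | methyl 1-ethynyl-5-formyl-5-(hydroxymethyl)-8a-methyldecahydronaphthalene-2-carboxylate (both epimers at the formyl-bearing carbon) | C[C@@]12CCCC(CO)(C=O)[C@H]1CC[C@H](C(=O)OC)[C@H]2C#C | intermediate
22 | methyl 1-ethynyl-5,5-bis(hydroxymethyl)-8a-methyldecahydronaphthalene-2-carboxylate (ring stereocentres as in 18) | C[C@@]12CCCC(CO)(CO)[C@H]1CC[C@H](C(=O)OC)[C@H]2C#C | intermediate
23 | acetonide of 22 (2,2-dimethyl-1,3-dioxane spiro-fused at C4; methyl ester and ethynyl retained) | C[C@@]12CCCC3(COC(C)(C)OC3)[C@H]1CC[C@H](C(=O)OC)[C@H]2C#C | intermediate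
24 | C17 primary alcohol (hydroxymethyl in place of the ester of 23) | C[C@@]12CCCC3(COC(C)(C)OC3)[C@H]1CC[C@H](CO)[C@H]2C#C | intermediate
25 | C9-vinyl alcohol (vinyl in place of the ethynyl group of 24) | C[C@@]12CCCC3(COC(C)(C)OC3)[C@H]1CC[C@H](CO)[C@H]2C=C | intermediate
26 | 3-bromofuran-2(5H)-one | BrC1=CCOC1=O | starting material
27 | bis(9-BBN) adduct of 25 (9-BBN on C12; C17 hydroxyl as its 9-BBN borinate) | C[C@@]12CCCC3(COC(C)(C)OC3)[C@H]1CC[C@H](COB4C5CCCC4CCC5)[C@H]2CCB4C5CCCC4CCC5 | intermediate
28 | butenolide alcohol (3-substituted furan-2(5H)-one on C12; C17 hydroxymethyl; acetonide) | C[C@@]12CCCC3(COC(C)(C)OC3)[C@H]1CC[C@H](CO)[C@H]2CCC4=CCOC4=O | intermediate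
29 | butenolide aldehyde acetonide (C17 formyl) | C[C@@]12CCCC3(COC(C)(C)OC3)[C@H]1CC[C@H](C=O)[C@H]2CCC4=CCOC4=O | intermediate
30 | (1R,2S,4aS,8aS)-5,5-bis(hydroxymethyl)-8a-methyl-1-[2-(2-oxo-2,5-dihydrofuran-3-yl)ethyl]decahydronaphthalene-2-carbaldehyde | C[C@@]12CCCC(CO)(CO)[C@H]1CC[C@H](C=O)[C@H]2CCC1=CCOC1=O | target

**Step count and risks**

Total step count: 18. Longest linear sequence: 18 steps (1 to 30); 2, 7, 9, 11 and 26 are bought and enter directly.

The three steps most likely to fail:

1. Step 9. The tertiary C10 radical may take hydrogen from the tin hydride before it closes ring B, may re-close onto the carbonyl and scramble C5, or may close on the wrong face to give the cis-fused decalin. The fallback sets out from 16 and comes back at 17; it separates ring expansion from ring closure. Copper dibromide (CuBr2, MeCN, 0 °C) opens the cyclopropanol with bromine-atom transfer to the tertiary bromo ketone F6, in which ring A is already formed. Slow addition of (Me3Si)3SiH with Et3B/air in toluene at rt, a poorer hydrogen donor at very low concentration, then regenerates the C10 radical for the 6-endo closure to 17.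

2. Step 7. The carbenoid may undergo 1,2-hydride shift to the conjugated enone faster than it adds to the alkene, or the acetyl carbenoid may give poor enantiofacial discrimination. The fallback sets out from 10 and comes back at 14; it uses the α-alkyl α-diazo ester class, for which low-temperature dirhodium cyclopropanation is established. Chloride 10 is alkylated with tert-butyl acetoacetate (K2CO3, NaI, DMF) to the tert-butyl keto ester F1. Deacetylative diazo transfer (4-acetamidobenzenesulfonyl azide, DBU) gives the tert-butyl diazo ester F2, and Rh2(PTTL)4 (enantiomer selected for the 1S,5S,6S product) at −78 °C gives the bicyclic tert-butyl ester F3. CF3CO2H frees the acid F4, (COCl)2 gives the acid chloride F5, and Me2Zn with Pd(PPh3)4 (acyl Negishi coupling) gives the methyl ketone 14.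

3. Step 11. The basic ylide may enolise the hindered C4 ketone instead of adding to it. The fallback sets out from 18 and comes back at 20. Corey–Chaykovsky methylenation (Me3S+ I−, KN(SiMe3)2, THF/DMSO, 0 °C), with a smaller and more nucleophilic ylide, gives the spiro-epoxide F7, and BF3·OEt2 in CH2Cl2 at −78 °C rearranges it (Meinwald rearrangement) to aldehyde 20.

Further compounds
F1 | step 7 | methyl (2Z)-2-[(3E)-8-(tert-butoxycarbonyl)-4-methyl-9-oxodec-3-en-1-yl]-5-(trimethylsilyl)pent-2-en-4-ynoate | CC(=O)C(CCC/C(C)=C/CC/C(C(=O)OC)=C/C#C[Si](C)(C)C)C(=O)OC(C)(C)C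
F2 | step 7 | methyl (2Z)-2-[(3E)-8-(tert-butoxycarbonyl)-8-diazo-4-methyloct-3-en-1-yl]-5-(trimethylsilyl)pent-2-en-4-ynoate | [N-]=[N+]=C(CCC/C(C)=C/CC/C(C(=O)OC)=C/C#C[Si](C)(C)C)C(=O)OC(C)(C)C
F3 | step 7 | methyl (2Z)-2-{2-[(1S,5S,6S)-1-(tert-butoxycarbonyl)-5-methylbicyclo[3.1.0]hexan-6-yl]ethyl}-5-(trimethylsilyl)pent-2-en-4-ynoate | CC(C)(C)OC(=O)[C@]12CCC[C@@]1(C)[C@@H]2CC/C(C(=O)OC)=C/C#C[Si](C)(C)C
F4 | step 7 | (1S,5S,6S)-6-[(3Z)-3-(methoxycarbonyl)-6-(trimethylsilyl)hex-3-en-5-yn-1-yl]-5-methylbicyclo[3.1.0]hexane-1-carboxylic acid | OC(=O)[C@]12CCC[C@@]1(C)[C@@H]2CC/C(C(=O)OC)=C/C#C[Si](C)(C)C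
F5 | step 7 | acid chloride of F4 | ClC(=O)[C@]12CCC[C@@]1(C)[C@@H]2CC/C(C(=O)OC)=C/C#C[Si](C)(C)C
F6 | step 9 | methyl (2Z)-2-[2-(2-bromo-2-methyl-6-oxocyclohexyl)ethyl]pent-2-en-4-ynoate (C5 as in 16; both bromide epimers) | CC1(Br)CCCC(=O)[C@H]1CC/C(C(=O)OC)=C/C#C
F7 | step 11 | spiro-oxirane at C4 of 18 (methyl ester and ethynyl retained; both epoxide epimers) | C[C@@]12CCCC3(CO3)[C@H]1CC[C@H](C(=O)OC)[C@H]2C#C
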